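**Retrosynthetic overview**
- Ring C is opened at O1–C2 (6-endo oxa-Michael addition–elimination on an o-hydroxyaryl ynone) and C4 is taken back to a silyl-protected carbinol, which gives a 6-(1-silyloxy-3-arylpropynyl)-2,3,4-trimethoxyphenol.
- The strategy rests on ring A: four contiguous oxygens (O1 on C8a, methoxyls on C8, C7 and C6) are followed by C5–H and C4a. C8a/C8/C7/C6 are the four carbons of a squarate and C5/C4a are a vinyl unit, so ring A is disconnected at C4a–C8a (6π electrocyclization of a dienylketene) to a 4-alkenyl-2,3,4-trimethoxycyclobutenone.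
- The cyclobutenone comes from dimethyl squarate, an (E)-vinyllithium (tin–lithium exchange) and MeOTf. The vinylstannane comes from the ring B lithium acetylide and (E)-3-(tributylstannyl)acrolein.
- Ring order: ring B is purchased, ring A is formed in the key step, ring C is closed last.

Key step: step 8

Remark: the target has no stereocentre. The carbinol and cyclobutenone stereocentres of the intermediates are carried as racemic mixtures and both are destroyed later. The (E)-β-stannyl isomer from the hydrostannation is assumed to be separable from its isomers by chromatography.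

**Route**

Step 1
Reactants: 1 3-hydroxy-4,5-dimethoxybenzaldehyde
Product: 2 3,4-dimethoxy-5-(methoxymethoxy)benzaldehyde
Conditions: MOMCl, iPr2NEt, CH2Cl2, 0 °C to rt
Reagents that add atoms: chloromethyl methyl ether (MOMCl), COCCl
Why: O-alkylation of the phenol (methoxymethyl protection) should be clean because the phenol is the only acidic nucleophile and the aldehyde is inert to these conditions.

Step 2
Reactants: 2 3,4-dimethoxy-5-(methoxymethoxy)benzaldehyde
Product: 3 5-ethynyl-1,2-dimethoxy-3-(methoxymethoxy)benzene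
Conditions: dimethyl (1-diazo-2-oxopropyl)phosphonate, K2CO3, MeOH, rt
Reagents that add atoms: dimethyl (1-diazo-2-oxopropyl)phosphonate, COP(=O)(OC)C(=[N+]=[N-])C(C)=O
Why: Ohira–Bestmann (Seyferth–Gilbert) homologation should convert the electron-rich aryl aldehyde directly to the terminal alkyne under mild base that leaves the methoxymethyl ether intact.

Step 3
Reactants: 4 propargyl alcohol
Product: 5 (E)-3-(tributylstannyl)prop-2-en-1-ol
Conditions: Bu3SnH, AIBN (cat.), neat, 80 °C; chromatography
Reagents that add atoms: tributyltin hydride, CCCC[SnH](CCCC)CCCC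
Why: Radical hydrostannation of the terminal alkyne is reversible at the stannyl-radical addition stage, so the (E)-β-stannyl alkene should be the main product and is separated from the minor isomers.

Step 4
Reactants: 5 (E)-3-(tributylstannyl)prop-2-en-1-ol
Product: 6 (E)-3-(tributylstannyl)prop-2-enal
Conditions: MnO2, CH2Cl2, rt
Reagents that add atoms: none
Why: MnO2 oxidation of the allylic alcohol should give the enal without touching the C–Sn bond or the alkene geometry.

Step 5
Reactants: 3 5-ethynyl-1,2-dimethoxy-3-(methoxymethoxy)benzene; 6 (E)-3-(tributylstannyl)prop-2-enal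
Product: 8 (E)-5-[3,4-dimethoxy-5-(methoxymethoxy)phenyl]-1-(tributylstannyl)pent-1-en-4-yn-3-ol (racemic), via lithium acetylide 7 (not isolated)
Conditions: n-BuLi (0.95 equiv to 3), THF, –78 °C; then 6, –78 °C; H2O
Reagents that add atoms: none
Why: Deprotonation of the terminal alkyne and 1,2-addition of the lithium acetylide to the enal carbonyl should give the secondary carbinol as a racemate, the acetylide being too weakly basic to attack the vinylstannane.

Step 6
Reactants: 8 (E)-5-[3,4-dimethoxy-5-(methoxymethoxy)phenyl]-1-(tributylstannyl)pent-1-en-4-yn-3-ol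
Product: 9 tert-butyl({(E)-5-[3,4-dimethoxy-5-(methoxymethoxy)phenyl]-1-(tributylstannyl)pent-1-en-4-yn-3-yl}oxy)dimethylsilane (racemic)
Conditions: TBSCl, imidazole, DMF, rt
Reagents that add atoms: tert-butyldimethylsilyl chloride, CC(C)(C)[Si](C)(C)Cl
Why: Imidazole-promoted silylation of the secondary alcohol should proceed under neutral conditions that the vinylstannane and the methoxymethyl ether tolerate.

Step 7
Reactants: 9 the silyl ether of step 6; 10 dimethyl squarate (3,4-dimethoxycyclobut-3-ene-1,2-dione)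
Product: 13 4-{(E)-3-[(tert-butyldimethylsilyl)oxy]-5-[3,4-dimethoxy-5-(methoxymethoxy)phenyl]pent-1-en-4-yn-1-yl}-2,3,4-trimethoxycyclobut-2-en-1-one (racemic mixture of both diastereomers), via vinyllithium 11 (not isolated), via lithium alkoxide 12 (not isolated)
Conditions: n-BuLi, THF, –78 °C; cannula into 10, THF, –78 °C; MeOTf, –78 to 0 °C; aq NaHCO3
Reagents that add atoms: methyl trifluoromethanesulfonate (MeOTf), COS(=O)(=O)C(F)(F)F
Why: Tin–lithium exchange with retention of the E geometry, 1,2-addition of the vinyllithium to one carbonyl of the squarate and O-methylation of the resulting lithium alkoxide by MeOTf should give the 4-alkenyl-4-methoxycyclobutenone, whose new quaternary centre is uncontrolled and irrelevant.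

Step 8
Reactants: 13 the 4-alkenyl-2,3,4-trimethoxycyclobutenone of step 7
Product: 16 6-{1-[(tert-butyldimethylsilyl)oxy]-3-[3,4-dimethoxy-5-(methoxymethoxy)phenyl]prop-2-yn-1-yl}-2,3,4-trimethoxyphenol (racemic), via dienylketene 14 (not isolated), via cyclohexadienone 15 (not isolated)
Conditions: PhMe (degassed, ca. 0.01 M), 110 °C
Reagents that add atoms: none
Why: Heating should open the cyclobutenone by conrotatory 4π cleavage of the C1–C4 bond to dienylketene 14, which closes by a thermally allowed disrotatory 6π electrocyclization between the ketene carbon and the distal alkene carbon (the future C8a–C4a bond) to cyclohexadienone 15, and enolization then gives the phenol. The closest known reaction type is the thermal ring expansion of squarate-derived 4-alkenyl-4-alkoxycyclobutenones to polyoxygenated phenols (Moore rearrangement). Ring A is closed as a six-membered carbocycle in a 6π-electrocyclic mode, and no new stereocentre remains because the sp3 carbon of 15 is lost on tautomerization and the quaternary carbon of 13 becomes aromatic C6. The step needs inward rotation of the alkenyl arm, which the C4 methoxyl secures by rotating outward as the donor, and the E alkene keeps the bulky silyloxypropargyl chain away from the ketene terminus. The oxygen pattern follows from connectivity: the ketene oxygen becomes the C8a hydroxyl, the squarate methoxyls end on C8 and C7, the methoxyl from MeOTf on C6, and the alkene carbons become C5–H and C4a.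

Step 9
Reactants: 16 the silyloxy phenol of step 8
Product: 17 6-{1-hydroxy-3-[3,4-dimethoxy-5-(methoxymethoxy)phenyl]prop-2-yn-1-yl}-2,3,4-trimethoxyphenol (racemic)
Conditions: Bu4NF, AcOH, THF, 0 °C to rt
Reagents that add atoms: none
Why: Fluoride-induced desilylation, buffered with acetic acid so that the o-hydroxybenzylic system is not exposed to strong base, should free the carbinol.

Step 10
Reactants: 17 the diol of step 9
Product: 18 3-[3,4-dimethoxy-5-(methoxymethoxy)phenyl]-1-(2-hydroxy-3,4,5-trimethoxyphenyl)prop-2-yn-1-one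
Conditions: MnO2 (activated, excess), CH2Cl2, rt
Reagents that add atoms: none
Why: MnO2 oxidation of the doubly activated (benzylic and propargylic) alcohol should be fast enough to give the o-hydroxyaryl ynone, which is stabilized by its intramolecular hydrogen bond, before the phenol ring is attacked.

Step 11
Reactants: 18 the o-hydroxyaryl ynone of step 10
Product: 20 2-[3,4-dimethoxy-5-(methoxymethoxy)phenyl]-6,7,8-trimethoxy-4H-chromen-4-one, via enaminone 19 (not isolated)
Conditions: Et2NH, EtOH, rt then 60 °C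
Reagents that add atoms: none
Why: Conjugate addition of Et2NH to the ynone gives the β-amino enone, and oxa-Michael addition–elimination by the phenol at the same β-carbon then forms O1–C2 with loss of Et2NH, which enforces the 6-endo flavone closure over 5-exo aurone formation.

Step 12
Reactants: 20 the methoxymethyl-protected flavone of step 11
Product: 21 2-(3-hydroxy-4,5-dimethoxyphenyl)-6,7,8-trimethoxy-4H-chromen-4-one (target)
Conditions: HCl, MeOH, 50 °C
Reagents that add atoms: none
Why: Acid-catalysed acetal exchange should remove the methoxymethyl group while the aryl methyl ethers and the flavone core, which has no labile 5-methoxyl, stay intact.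

**Compound list**
1 | 3-hydroxy-4,5-dimethoxybenzaldehyde | COc1cc(C=O)cc(O)c1OC | starting material
2 | 3,4-dimethoxy-5-(methoxymethoxy)benzaldehyde | COCOc1cc(C=O)cc(OC)c1OC | intermediate
3 | 5-ethynyl-1,2-dimethoxy-3-(methoxymethoxy)benzene | C#Cc1cc(OC)c(OC)c(OCOC)c1 | intermediate
4 | propargyl alcohol (prop-2-yn-1-ol) | C#CCO | starting material
5 | (E)-3-(tributylstannyl)prop-2-en-1-ol | CCCC[Sn](CCCC)(CCCC)/C=C/CO | intermediate
6 | (E)-3-(tributylstannyl)prop-2-enal | CCCC[Sn](CCCC)(CCCC)/C=C/C=O | intermediate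
7 | lithium [3,4-dimethoxy-5-(methoxymethoxy)phenyl]acetylide | [Li]C#Cc1cc(OC)c(OC)c(OCOC)c1 | intermediate
8 | (E)-5-[3,4-dimethoxy-5-(methoxymethoxy)phenyl]-1-(tributylstannyl)pent-1-en-4-yn-3-ol (racemic) | CCCC[Sn](CCCC)(CCCC)/C=C/C(O)C#Cc1cc(OC)c(OC)c(OCOC)c1 | intermediate
9 | tert-butyl({(E)-5-[3,4-dimethoxy-5-(methoxymethoxy)phenyl]-1-(tributylstannyl)pent-1-en-4-yn-3-yl}oxy)dimethylsilane (racemic) | CCCC[Sn](CCCC)(CCCC)/C=C/C(O[Si](C)(C)C(C)(C)C)C#Cc1cc(OC)c(OC)c(OCOC)c1 | intermediate
10 | dimethyl squarate (3,4-dimethoxycyclobut-3-ene-1,2-dione) | COC1=C(OC)C(=O)C1=O | starting material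
11 | (E)-3-[(tert-butyldimethylsilyl)oxy]-5-[3,4-dimethoxy-5-(methoxymethoxy)phenyl]pent-1-en-4-yn-1-yllithium (racemic) | [Li]/C=C/C(O[Si](C)(C)C(C)(C)C)C#Cc1cc(OC)c(OC)c(OCOC)c1 | intermediate
12 | lithium alkoxide of the 4-alkenyl-4-hydroxy-2,3-dimethoxycyclobut-2-en-1-one (alkene E, diastereomer mixture) | COC1=C(OC)C(O[Li])(/C=C/C(O[Si](C)(C)C(C)(C)C)C#Cc2cc(OC)c(OC)c(OCOC)c2)C1=O | intermediate
13 | 4-{(E)-3-[(tert-butyldimethylsilyl)oxy]-5-[3,4-dimethoxy-5-(methoxymethoxy)phenyl]pent-1-en-4-yn-1-yl}-2,3,4-trimethoxycyclobut-2-en-1-one (racemic, both diastereomers) | COC1=C(OC)C(OC)(/C=C/C(O[Si](C)(C)C(C)(C)C)C#Cc2cc(OC)c(OC)c(OCOC)c2)C1=O | intermediate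
14 | dienylketene: (3Z,5E)-7-[(tert-butyldimethylsilyl)oxy]-9-aryl-2,3,4-trimethoxynona-1,3,5-trien-8-yn-1-one, alkenyl arm cis to the ketenyl group | O=C=C(OC)/C(OC)=C(OC)\C=C\C(O[Si](C)(C)C(C)(C)C)C#Cc1cc(OC)c(OC)c(OCOC)c1 | intermediate
15 | 6-{1-[(tert-butyldimethylsilyl)oxy]-3-[3,4-dimethoxy-5-(methoxymethoxy)phenyl]prop-2-yn-1-yl}-2,3,4-trimethoxycyclohexa-2,4-dien-1-one (stereoisomer mixture) | COC1=CC(C(O[Si](C)(C)C(C)(C)C)C#Cc2cc(OC)c(OC)c(OCOC)c2)C(=O)C(OC)=C1OC | intermediate
16 | 6-{1-[(tert-butyldimethylsilyl)oxy]-3-[3,4-dimethoxy-5-(methoxymethoxy)phenyl]prop-2-yn-1-yl}-2,3,4-trimethoxyphenol (racemic) | COc1cc(C(O[Si](C)(C)C(C)(C)C)C#Cc2cc(OC)c(OC)c(OCOC)c2)c(O)c(OC)c1OC | intermediate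
17 | 6-{1-hydroxy-3-[3,4-dimethoxy-5-(methoxymethoxy)phenyl]prop-2-yn-1-yl}-2,3,4-trimethoxyphenol (racemic) | COc1cc(C(O)C#Cc2cc(OC)c(OC)c(OCOC)c2)c(O)c(OC)c1OC | intermediate
18 | 3-[3,4-dimethoxy-5-(methoxymethoxy)phenyl]-1-(2-hydroxy-3,4,5-trimethoxyphenyl)prop-2-yn-1-one | COc1cc(C(=O)C#Cc2cc(OC)c(OC)c(OCOC)c2)c(O)c(OC)c1OC | intermediate
19 | 3-(diethylamino)-3-[3,4-dimethoxy-5-(methoxymethoxy)phenyl]-1-(2-hydroxy-3,4,5-trimethoxyphenyl)prop-2-en-1-one (alkene geometry not defined) | CCN(CC)C(=CC(=O)c1cc(OC)c(OC)c(OC)c1O)c1cc(OC)c(OC)c(OCOC)c1 | intermediate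
20 | 2-[3,4-dimethoxy-5-(methoxymethoxy)phenyl]-6,7,8-trimethoxy-4H-chromen-4-one | COCOc1cc(-c2cc(=O)c3cc(OC)c(OC)c(OC)c3o2)cc(OC)c1OC | intermediate
21 | 2-(3-hydroxy-4,5-dimethoxyphenyl)-6,7,8-trimethoxy-4H-chromen-4-one | COc1cc(-c2cc(=O)c3cc(OC)c(OC)c(OC)c3o2)cc(O)c1OC | target

**Step count**
Total: 12 steps. Longest linear sequence: 10 steps (from 1 through steps 1, 2 and 5–12; equally from 4 through steps 3–12).

**Steps most likely to fail**

1. Step 7. The carbinol C–H of 9 is allylic, propargylic and α to the silyloxy group, so n-BuLi or the vinyllithium may remove it before tin–lithium exchange is complete, which would starve the squarate addition. O-methylation of the hindered alkoxide may also lag. The fallback sets out from 6 and moves the acidic carbinol out of the organolithium step. Acetalization of 6 (HC(OEt)3, EtOH, cat. pyridinium p-toluenesulfonate) should give (E)-tributyl(3,3-diethoxyprop-1-en-1-yl)stannane F1. Tin–lithium exchange (n-BuLi, THF, –78 °C), addition to 10 and quenching with MeOTf should give 4-[(E)-3,3-diethoxyprop-1-en-1-yl]-2,3,4-trimethoxycyclobut-2-en-1-one F2. The same thermal ring expansion (PhMe, 110 °C) should give 6-(diethoxymethyl)-2,3,4-trimethoxyphenol F3, and dilute aqueous HCl in THF should release 2-hydroxy-3,4,5-trimethoxybenzaldehyde F4. Addition of 2.2 equivalents of lithium acetylide 7 (THF, –78 to 0 °C; the first equivalent forms the phenoxide) should give diol 17, where the route is rejoined.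

2. Step 8. After ring opening, the ketene may oligomerize or be trapped instead of cyclizing. At 110 °C the new phenol may also take over the silyl group or expel silanol towards an o-quinone methide, and the electron-rich phenol may be oxidized by traces of air. The fallback sets out from 2 and gives up the electrocyclization for classical chalcone chemistry. Commercial 2,3,4-trimethoxyphenol is C-acetylated ortho to the hydroxyl (AcOH, BF3·OEt2, 90 °C, Fries-type acylation) to 1-(2-hydroxy-3,4,5-trimethoxyphenyl)ethan-1-one F5. Claisen–Schmidt condensation of F5 with 2 (KOH, EtOH, rt) should give (E)-3-[3,4-dimethoxy-5-(methoxymethoxy)phenyl]-1-(2-hydroxy-3,4,5-trimethoxyphenyl)prop-2-en-1-one F6. Oxidative cyclization (cat. I2, DMSO, 120 °C) should give flavone 20, where the route is rejoined; any loss of the methoxymethyl group in this step would lead on to 21 directly.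

3. Step 10. Oxidation of the electron-rich p-methoxyphenol ring to a quinone, or oxidative coupling at the free phenol, may outrun oxidation of the carbinol. The fallback sets out from 16 and masks the phenol before the oxidation. Acetylation (Ac2O, pyridine, cat. DMAP) should give 6-{1-[(tert-butyldimethylsilyl)oxy]-3-[3,4-dimethoxy-5-(methoxymethoxy)phenyl]prop-2-yn-1-yl}-2,3,4-trimethoxyphenyl acetate F7. Desilylation under acidic conditions that suppress acyl migration (HF·pyridine, THF/pyridine, 0 °C) should give 6-{1-hydroxy-3-[3,4-dimethoxy-5-(methoxymethoxy)phenyl]prop-2-yn-1-yl}-2,3,4-trimethoxyphenyl acetate F8. Dess–Martin periodinane (NaHCO3, CH2Cl2, rt) should give 6-{3-[3,4-dimethoxy-5-(methoxymethoxy)phenyl]prop-2-ynoyl}-2,3,4-trimethoxyphenyl acetate F9. Et2NH in EtOH (rt to 60 °C) should then add to the ynone, cleave the aryl acetate by aminolysis and close ring C to flavone 20, where the route is rejoined.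

**Further compounds**
F1 | step 7 | (E)-tributyl(3,3-diethoxyprop-1-en-1-yl)stannane | CCCC[Sn](CCCC)(CCCC)/C=C/C(OCC)OCC
F2 | step 7 | 4-[(E)-3,3-diethoxyprop-1-en-1-yl]-2,3,4-trimethoxycyclobut-2-en-1-one (racemic) | CCOC(OCC)/C=C/C1(OC)C(OC)=C(OC)C1=O
F3 | step 7 | 6-(diethoxymethyl)-2,3,4-trimethoxyphenol | CCOC(OCC)c1cc(OC)c(OC)c(OC)c1O
F4 | step 7 | 2-hydroxy-3,4,5-trimethoxybenzaldehyde | COc1cc(C=O)c(O)c(OC)c1OC
F5 | step 8 | 1-(2-hydroxy-3,4,5-trimethoxyphenyl)ethan-1-one | CC(=O)c1cc(OC)c(OC)c(OC)c1O
F6 | step 8 | (E)-3-[3,4-dimethoxy-5-(methoxymethoxy)phenyl]-1-(2-hydroxy-3,4,5-trimethoxyphenyl)prop-2-en-1-one | COCOc1cc(/C=C/C(=O)c2cc(OC)c(OC)c(OC)c2O)cc(OC)c1OC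
F7 | step 10 | 6-{1-[(tert-butyldimethylsilyl)oxy]-3-[3,4-dimethoxy-5-(methoxymethoxy)phenyl]prop-2-yn-1-yl}-2,3,4-trimethoxyphenyl acetate (racemic) | COc1cc(C(O[Si](C)(C)C(C)(C)C)C#Cc2cc(OC)c(OC)c(OCOC)c2)c(OC(C)=O)c(OC)c1OC
F8 | step 10 | 6-{1-hydroxy-3-[3,4-dimethoxy-5-(methoxymethoxy)phenyl]prop-2-yn-1-yl}-2,3,4-trimethoxyphenyl acetate (racemic) | COc1cc(C(O)C#Cc2cc(OC)c(OC)c(OCOC)c2)c(OC(C)=O)c(OC)c1OC
F9 | step 10 | 6-{3-[3,4-dimethoxy-5-(methoxymethoxy)phenyl]prop-2-ynoyl}-2,3,4-trimethoxyphenyl acetate | COc1cc(C(=O)C#Cc2cc(OC)c(OC)c(OCOC)c2)c(OC(C)=O)c(OC)c1OC
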